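**Retrosynthetic overview**
- Last bond made: C5–propenyl, by Suzuki–Miyaura coupling of aryl bromide 10 with the (E)-propenylboronate 11, so the E geometry is bought rather than made.
- Key disconnection: the C3a–C3 bond of the dihydrofuran ring, closed by a 5-exo-trig aryl radical cyclization of the (R)-1-arylallyl 2-iodoaryl ether 7. This dihydrofuran ring is the only ring formed in the route; both benzene rings are bought.
- Enabling feature: C3 carries only a methyl group and sits next to the ether carbon C2 (bonded to O1 and the trimethoxyphenyl ring). C2–C3–CH3 is therefore a reduced vinyl group, and O1–C2(aryl)–CH=CH2 is a branched allyl aryl ether whose internal alkene carbon lies five atoms from C3a, the ring A carbon ortho to O1.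
- Ether 7 comes from iridium-catalysed asymmetric allylic etherification of iodophenol 5 with cinnamyl carbonate 3, which sets C2 (R). C3 is then set from C2 during the ring closure (trans).
- 3 comes from methyl 3,4,5-trimethoxycinnamate 1 (reduction, carbonate formation); 5 comes from 4-bromo-2-methoxyphenol 4 (ortho iodination).

Key step: step 5

Assumption: 1, 4 and 11 are taken as commercial, and the (Ra,Rc,Rc) ligand is taken to give the R ether, as this catalyst family does with cinnamyl carbonates and heteroatom nucleophiles; the mirror-image ligand would be used if the sense proved opposite.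

Step 1
Reactants: 1 methyl (2E)-3-(3,4,5-trimethoxyphenyl)prop-2-enoate
Product: 2 (2E)-3-(3,4,5-trimethoxyphenyl)prop-2-en-1-ol
Conditions: i-Bu2AlH (2.2 equiv), CH2Cl2, −78 °C; aqueous potassium sodium tartrate work-up
Reagents that add atoms: none
Why: Ester reduction by an aluminium hydride: i-Bu2AlH delivers hydride twice to the ester carbonyl (1,2-reduction) at low temperature and leaves the conjugated E double bond in place.

Step 2
Reactants: 2 (2E)-3-(3,4,5-trimethoxyphenyl)prop-2-en-1-ol
Product: 3 methyl (2E)-3-(3,4,5-trimethoxyphenyl)prop-2-en-1-yl carbonate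
Conditions: ClCO2Me, pyridine, CH2Cl2, 0 °C
Reagents that add atoms: methyl chloroformate, COC(=O)Cl
Why: O-acylation of a primary alcohol by a chloroformate (carbonate formation) installs the leaving group that the allylic substitution needs.

Step 3
Reactants: 4 4-bromo-2-methoxyphenol
Product: 5 4-bromo-2-iodo-6-methoxyphenol
Conditions: N-iodosuccinimide, p-TsOH (cat.), MeCN, rt
Reagents that add atoms: N-iodosuccinimide, O=C1CCC(=O)N1I
Why: Electrophilic aromatic iodination: the hydroxyl group directs to its only free ortho position, the para position being blocked by bromine, so iodine enters at the carbon that becomes C3a.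

Step 4
Reactants: 3 methyl (2E)-3-(3,4,5-trimethoxyphenyl)prop-2-en-1-yl carbonate; 5 4-bromo-2-iodo-6-methoxyphenol
Product: 7 5-bromo-1-iodo-3-methoxy-2-{[(1R)-1-(3,4,5-trimethoxyphenyl)prop-2-en-1-yl]oxy}benzene, via lithium aryloxide 6 (not isolated)
Conditions: 5, LiN(SiMe3)2, THF, 0 °C; then 3, [Ir(cod)Cl]2 (2 mol %), (Ra,Rc,Rc)-O,O'-(1,1'-binaphthyl-2,2'-diyl) N,N-bis(1-phenylethyl)phosphoramidite (4 mol %), THF, rt to 50 °C
Reagents that add atoms: lithium bis(trimethylsilyl)amide, [Li+].C[Si](C)(C)[N-][Si](C)(C)C (supplies the lithium of intermediate 6 only; 7 keeps no reagent atoms)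
Why: Iridium-catalysed asymmetric allylic etherification: the cyclometalated iridium–phosphoramidite complex ionises carbonate 3 and the aryloxide attacks the aryl-substituted allyl terminus from the face fixed by the ligand, so the branched ether forms and the C2 stereocentre is set as R under catalyst control.

Step 5
Reactants: 7 5-bromo-1-iodo-3-methoxy-2-{[(1R)-1-(3,4,5-trimethoxyphenyl)prop-2-en-1-yl]oxy}benzene
Product: 10 (2R,3R)-5-bromo-7-methoxy-3-methyl-2-(3,4,5-trimethoxyphenyl)-2,3-dihydro-1-benzofuran, via aryl radical 8 (not isolated), via primary alkyl radical 9 (not isolated)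
Conditions: (Me3Si)3SiH (1.2 equiv), Et3B (0.2 equiv), air, toluene (0.02 mol/L), 0 °C to rt
Reagents that add atoms: none
Why: Ethyl radicals from Et3B and oxygen start a silyl radical chain in which the tris(trimethylsilyl)silyl radical abstracts iodine from 7, the σ-aryl radical 8 adds to the internal vinyl carbon, and the primary radical 9 takes a hydrogen atom from the silane to give the C3 methyl group. The closest known reaction type is the aryl radical cyclization of 2-haloaryl allyl ethers to 3-methyl-2,3-dihydrobenzofurans. The dihydrofuran ring is closed in the 5-exo-trig mode by forming the bond between C3a (the arene carbon ortho to the ether oxygen) and C3. The new C3 stereocentre is controlled by the existing C2 stereocentre: in the chair-like 5-exo transition state the trimethoxyphenyl group on the allylic carbon sits pseudo-equatorial and away from the terminal CH2, so the methyl group should end up trans to the aryl group, giving (2R,3R) with C2 untouched. The step needs iodine to be abstracted in preference to bromine and ring closure to outrun hydrogen capture and attack of 8 on the trimethoxyphenyl ring; the weaker carbon–iodine bond, the very fast cyclization of 2-(allyloxy)aryl radicals and the dilute silane secure this.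

Step 6
Reactants: 10 (2R,3R)-5-bromo-7-methoxy-3-methyl-2-(3,4,5-trimethoxyphenyl)-2,3-dihydro-1-benzofuran; 11 4,4,5,5-tetramethyl-2-[(1E)-prop-1-en-1-yl]-1,3,2-dioxaborolane
Product: 12 (2R,3R)-7-methoxy-3-methyl-5-[(1E)-prop-1-en-1-yl]-2-(3,4,5-trimethoxyphenyl)-2,3-dihydro-1-benzofuran
Conditions: Pd(dppf)Cl2 (5 mol %), K2CO3, 1,4-dioxane/H2O, 80 °C
Reagents that add atoms: none
Why: Suzuki–Miyaura coupling of an aryl bromide with an alkenylboronate, which transfers the propenyl group with retention of its E geometry and does not touch the two stereocentres under mildly basic conditions.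

**Compound list**
1 | methyl (2E)-3-(3,4,5-trimethoxyphenyl)prop-2-enoate | COC(=O)/C=C/c1cc(OC)c(OC)c(OC)c1 | starting material
2 | (2E)-3-(3,4,5-trimethoxyphenyl)prop-2-en-1-ol | OC/C=C/c1cc(OC)c(OC)c(OC)c1 | intermediate
3 | methyl (2E)-3-(3,4,5-trimethoxyphenyl)prop-2-en-1-yl carbonate | COC(=O)OC/C=C/c1cc(OC)c(OC)c(OC)c1 | intermediate
4 | 4-bromo-2-methoxyphenol | COc1cc(Br)ccc1O | starting material
5 | 4-bromo-2-iodo-6-methoxyphenol | Oc1c(I)cc(Br)cc1OC | intermediate
6 | lithium 4-bromo-2-iodo-6-methoxyphenolate | [Li+].[O-]c1c(I)cc(Br)cc1OC | intermediate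
7 | 5-bromo-1-iodo-3-methoxy-2-{[(1R)-1-(3,4,5-trimethoxyphenyl)prop-2-en-1-yl]oxy}benzene | C=C[C@H](c1cc(OC)c(OC)c(OC)c1)Oc1c(I)cc(Br)cc1OC | intermediate
8 | 5-bromo-3-methoxy-2-{[(1R)-1-(3,4,5-trimethoxyphenyl)prop-2-en-1-yl]oxy}phenyl radical | C=C[C@H](c1cc(OC)c(OC)c(OC)c1)Oc1[c]cc(Br)cc1OC | intermediate
9 | [(2R,3R)-5-bromo-7-methoxy-2-(3,4,5-trimethoxyphenyl)-2,3-dihydro-1-benzofuran-3-yl]methyl radical | Brc1cc(OC)c2c(c1)[C@@H]([CH2])[C@H](c1cc(OC)c(OC)c(OC)c1)O2 | intermediate
10 | (2R,3R)-5-bromo-7-methoxy-3-methyl-2-(3,4,5-trimethoxyphenyl)-2,3-dihydro-1-benzofuran (trans) | Brc1cc(OC)c2c(c1)[C@@H](C)[C@H](c1cc(OC)c(OC)c(OC)c1)O2 | intermediate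
11 | 4,4,5,5-tetramethyl-2-[(1E)-prop-1-en-1-yl]-1,3,2-dioxaborolane | C/C=C/B1OC(C)(C)C(C)(C)O1 | starting material
12 | (2R,3R)-7-methoxy-3-methyl-5-[(1E)-prop-1-en-1-yl]-2-(3,4,5-trimethoxyphenyl)-2,3-dihydro-1-benzofuran (trans) | C/C=C/c1cc(OC)c2c(c1)[C@@H](C)[C@H](c1cc(OC)c(OC)c(OC)c1)O2 | target

Total step count: 6. Longest linear sequence: 5 steps (steps 1, 2, 4, 5, 6).

**Steps most likely to fail**

Step 5 (key step). The closure may be insufficiently trans-selective, because C3 is set only by the conformational preference of the C2 substituent, and part of the aryl radical may be diverted by attack on the trimethoxyphenyl ring. The fallback sets out from 2 (with 5 as the phenol partner) and comes back to the route at 10; it closes the same C3a–C3 bond by a stereospecific SN2 ring closure instead. Sharpless asymmetric epoxidation of 2 (Ti(OiPr)4, diisopropyl (2S,3S)-tartrate, t-BuOOH, 4 Å sieves, CH2Cl2, −20 °C) should give [(2R,3R)-3-(3,4,5-trimethoxyphenyl)oxiran-2-yl]methanol F1. Opening of F1 by the aryloxide of 5 at the benzylic carbon with inversion (aqueous NaOH, 70 °C, as is usual for 3-arylglycidols) should give (2R,3S)-3-(4-bromo-2-iodo-6-methoxyphenoxy)-3-(3,4,5-trimethoxyphenyl)propane-1,2-diol F2. Mitsunobu cyclodehydration through the primary hydroxyl group (PPh3, DIAD, THF) should give the erythro epoxy ether 5-bromo-1-iodo-3-methoxy-2-{(S)-[(2R)-oxiran-2-yl](3,4,5-trimethoxyphenyl)methoxy}benzene F3. Iodine–lithium exchange (n-BuLi, THF, −100 °C, then warming) followed by Parham-type 5-exo-tet opening of the epoxide at its internal carbon with inversion should give [(2R,3S)-5-bromo-7-methoxy-2-(3,4,5-trimethoxyphenyl)-2,3-dihydro-1-benzofuran-3-yl]methanol F4, trans by stereospecificity. Tosylation (TsCl, pyridine) to [(2R,3S)-5-bromo-7-methoxy-2-(3,4,5-trimethoxyphenyl)-2,3-dihydro-1-benzofuran-3-yl]methyl 4-methylbenzenesulfonate F5 and reduction with LiBHEt3 (THF, 0 °C) then give 10.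

Step 4. The doubly ortho-substituted, weakly nucleophilic aryloxide may attack the allyl–iridium complex slowly or at the unsubstituted terminus, and the branched ether, which carries a good aryloxide leaving group, may re-ionise and lose enantiomeric purity. The fallback sets out from 5 and comes back to the route at 7; it uses stereospecific substitution instead of asymmetric catalysis. Addition of CH2=CHMgBr to commercial 3,4,5-trimethoxybenzaldehyde (THF, 0 °C) gives racemic 1-(3,4,5-trimethoxyphenyl)prop-2-en-1-ol F6. Lipase-catalysed kinetic resolution (Candida antarctica lipase B, vinyl acetate, MTBE) should leave (1S)-1-(3,4,5-trimethoxyphenyl)prop-2-en-1-ol F7 unreacted, while the R enantiomer is removed as (1R)-1-(3,4,5-trimethoxyphenyl)prop-2-en-1-yl acetate F8. Mitsunobu etherification of F7 with 5 (PPh3, DIAD, toluene, −20 °C) with inversion then gives 7.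

Step 6. Oxidative addition at the electron-rich aryl bromide may be slow, so that protodeboronation of the alkenylboronate or partial E/Z isomerisation competes. The fallback sets out from 10 and comes back to the route at 12; it uses carbonyl olefination instead of cross-coupling. Bromine–lithium exchange on 10 (n-BuLi, THF, −78 °C) and quenching with DMF gives (2R,3R)-7-methoxy-3-methyl-2-(3,4,5-trimethoxyphenyl)-2,3-dihydro-1-benzofuran-5-carbaldehyde F9. Julia–Kocienski olefination with 5-(ethylsulfonyl)-1-phenyl-1H-tetrazole (KN(SiMe3)2, DME, −60 °C to rt) should then give the E-propenyl group of 12.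

**Further compounds**
F1 | step 5 | [(2R,3R)-3-(3,4,5-trimethoxyphenyl)oxiran-2-yl]methanol | OC[C@H]1O[C@@H]1c1cc(OC)c(OC)c(OC)c1
F2 | step 5 | (2R,3S)-3-(4-bromo-2-iodo-6-methoxyphenoxy)-3-(3,4,5-trimethoxyphenyl)propane-1,2-diol | O[C@H](CO)[C@H](c1cc(OC)c(OC)c(OC)c1)Oc1c(I)cc(Br)cc1OC
F3 | step 5 | 5-bromo-1-iodo-3-methoxy-2-{(S)-[(2R)-oxiran-2-yl](3,4,5-trimethoxyphenyl)methoxy}benzene | C1O[C@H]1[C@H](c1cc(OC)c(OC)c(OC)c1)Oc1c(I)cc(Br)cc1OC
F4 | step 5 | [(2R,3S)-5-bromo-7-methoxy-2-(3,4,5-trimethoxyphenyl)-2,3-dihydro-1-benzofuran-3-yl]methanol | Brc1cc(OC)c2c(c1)[C@@H](CO)[C@H](c1cc(OC)c(OC)c(OC)c1)O2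
F5 | step 5 | [(2R,3S)-5-bromo-7-methoxy-2-(3,4,5-trimethoxyphenyl)-2,3-dihydro-1-benzofuran-3-yl]methyl 4-methylbenzenesulfonate | Brc1cc(OC)c2c(c1)[C@@H](COS(=O)(=O)c1ccc(C)cc1)[C@H](c1cc(OC)c(OC)c(OC)c1)O2
F6 | step 4 | racemic 1-(3,4,5-trimethoxyphenyl)prop-2-en-1-ol | C=CC(O)c1cc(OC)c(OC)c(OC)c1
F7 | step 4 | (1S)-1-(3,4,5-trimethoxyphenyl)prop-2-en-1-ol | C=C[C@H](O)c1cc(OC)c(OC)c(OC)c1
F8 | step 4 | (1R)-1-(3,4,5-trimethoxyphenyl)prop-2-en-1-yl acetate | C=C[C@@H](OC(C)=O)c1cc(OC)c(OC)c(OC)c1
F9 | step 6 | (2R,3R)-7-methoxy-3-methyl-2-(3,4,5-trimethoxyphenyl)-2,3-dihydro-1-benzofuran-5-carbaldehyde | O=Cc1cc(OC)c2c(c1)[C@@H](C)[C@H](c1cc(OC)c(OC)c(OC)c1)O2
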